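The benzene ring is built last. Ar1 is the ring carbon bearing the ketone, with oxygen on Ar2 and Ar4. This 1-acyl-2,4-dioxygenated arene is the feature the key step exploits: Ar1 and Ar6 come from an ethynyl ketone, Ar2 to Ar5 from a 1,1,3-trioxygenated butadiene. One thermal cycloaddition–elimination forms Ar1–Ar2 and Ar5–Ar6, closes the only ring and delivers the two oxygens already differentiated. No acid, base or metal is involved, so the monosubstituted alkene, both trisubstituted alkenes and the quaternary stereocentre pass through untouched. The precursor is the enantiopure terminal ynone carrying the whole terpenoid chain, its stereocentre set by iridium-catalysed allylic alkylation of farnesyl carbonate.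

Key step: step 9

Remark on the structures: the ynone, the diene and the cycloaddition product were checked against the target (acyl on Ar1, methoxy on Ar2, hydroxyl on Ar4, same arrangement at the quaternary carbon) and need no correction. The target and intermediates 6, 7, 8 and 17 are (R) at that carbon; malonate 5 is (S) only because the CIP ranking of its substituents differs.

Assumption: (S)-5 requires the malonate to attack the Si face of C3 of the (2E)-allyl unit. The ligand enantiomer that directs it there is fixed in a first run, and the step is written for that enantiomer.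

Step 1
Reactants: 1 (2E,6E)-farnesol
Product: 2 methyl (2E,6E)-3,7,11-trimethyldodeca-2,6,10-trien-1-yl carbonate
Conditions: ClCO2Me, pyridine, CH2Cl2, 0 °C → rt
Reagents that add atoms: methyl chloroformate, COC(=O)Cl
Why: O-acylation of a primary allylic alcohol by a chloroformate (carbonate formation) is fast at 0 °C and touches neither the alkenes nor the (2E) geometry.

Step 2
Reactants: 2 methyl (2E,6E)-3,7,11-trimethyldodeca-2,6,10-trien-1-yl carbonate; 3 dimethyl malonate
Product: 5 dimethyl 2-[(3S,6E)-3,7,11-trimethyldodeca-1,6,10-trien-3-yl]propanedioate, via iodozinc enolate of dimethyl malonate 4 (not isolated)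
Conditions: 3, NaHMDS, ZnI2, THF, rt (forms 4); [Ir(cod)Cl]2 (2 mol%), BINOL N,N-bis(1-phenylethyl)phosphoramidite (4 mol%, all-like diastereomer, enantiomer giving (S)-5), TBD (10 mol%), THF, rt; then 2 and 4, rt; aq. work-up
Reagents that add atoms: none
Why: Iridium-catalysed asymmetric allylic alkylation (branch-selective Tsuji–Trost-type substitution), in which the cyclometalated iridium–phosphoramidite catalyst ionises the carbonate and the soft zinc malonate attacks the disubstituted allyl terminus C3, the ligand steering it to the Si face so that the quaternary centre is set as (S) under catalyst control.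

Step 3
Reactants: 5 dimethyl 2-[(3S,6E)-3,7,11-trimethyldodeca-1,6,10-trien-3-yl]propanedioate
Product: 6 methyl (3R,6E)-3-ethenyl-3,7,11-trimethyldodeca-6,10-dienoate
Conditions: LiCl, H2O, DMSO, 150 °C
Reagents that add atoms: none
Why: Krapcho dealkoxycarbonylation, in which chloride demethylates one ester by SN2 and the carboxylate loses CO2, tolerates the neighbouring quaternary carbon and cannot affect a stereocentre that bears no hydrogen.

Step 4
Reactants: 6 methyl (3R,6E)-3-ethenyl-3,7,11-trimethyldodeca-6,10-dienoate
Product: 7 (3R,6E)-3-ethenyl-N-methoxy-N,3,7,11-tetramethyldodeca-6,10-dienamide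
Conditions: MeNH(OMe)·HCl, i-PrMgCl, THF, −20 → 0 °C
Reagents that add atoms: N,O-dimethylhydroxylamine hydrochloride, CNOC.Cl
Why: Weinreb amide synthesis by direct aminolysis of the methyl ester with the magnesium amide of N,O-dimethylhydroxylamine, whose chelated adduct resists further attack while the inert quaternary centre is two atoms away.

Step 5
Reactants: 7 (3R,6E)-3-ethenyl-N-methoxy-N,3,7,11-tetramethyldodeca-6,10-dienamide
Product: 8 (5R,8E)-5-ethenyl-5,9,13-trimethyltetradeca-8,12-dien-1-yn-3-one
Conditions: HC≡CMgBr, THF, 0 °C → rt; inverse quench into cold 1 M HCl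
Reagents that add atoms: ethynylmagnesium bromide, C#C[Mg]Br
Why: Weinreb ketone synthesis, in which the alkynyl Grignard reagent adds once to a magnesium chelate that collapses to the ynone only on the cold acidic quench, which also protonates the released amine so that it cannot add to the ynone in conjugate fashion.

Step 6
Reactants: 9 acetyl chloride; 10 1,1-dichloroethene
Product: 12 4,4-dichlorobut-3-en-2-one, via 4,4,4-trichlorobutan-2-one 11 (not isolated)
Conditions: AlCl3, CH2Cl2, 0 °C → rt; ice/aq. HCl; then distillation (−HCl)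
Reagents that add atoms: none
Why: AlCl3-promoted acylation of an alkene (Friedel–Crafts acylation of the Darzens–Nenitzescu kind) gives the β-trichloromethyl ketone through the chlorine-stabilised cation, and this loses HCl by β-elimination to the conjugated dichlorovinyl ketone.

Step 7
Reactants: 12 4,4-dichlorobut-3-en-2-one
Product: 13 4,4-dimethoxybut-3-en-2-one
Conditions: NaOMe, MeOH, 0 °C → rt
Reagents that add atoms: sodium methoxide, C[O-].[Na+]
Why: Two successive addition–elimination events (nucleophilic vinylic substitution) at the β-carbon of this vinylogous acid chloride replace both chlorides by methoxide.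

Step 8
Reactants: 13 4,4-dimethoxybut-3-en-2-one
Product: 14 1,1-dimethoxy-3-(trimethylsilyloxy)buta-1,3-diene
Conditions: Me3SiCl, Et3N, ZnCl2 (cat.), Et2O/PhMe, 40 °C; filtration and distillation under exclusion of moisture
Reagents that add atoms: chlorotrimethylsilane, C[Si](C)(C)Cl
Why: Silyl enol ether formation by soft enolisation, which can occur only toward the methyl group, gives the cross-conjugated 2-silyloxydiene.

Step 9
Reactants: 8 (5R,8E)-5-ethenyl-5,9,13-trimethyltetradeca-8,12-dien-1-yn-3-one; 14 1,1-dimethoxy-3-(trimethylsilyloxy)buta-1,3-diene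
Product: 17 (3R,6E)-3-ethenyl-1-(4-hydroxy-2-methoxyphenyl)-3,7,11-trimethyldodeca-6,10-dien-1-one, via dimethoxycyclohexadiene cycloadduct 15 (not isolated), via aryl trimethylsilyl ether 16 (not isolated)
Conditions: 14 (2.5 equiv), PhMe, rt → 80 °C; then 0.1 M HCl, THF, 0 °C
Reagents that add atoms: none
Why: The ketene acetal and the silyl enol ether polarise the diene so that its CH2 terminus carries the largest HOMO coefficient and adds to the terminal (β) carbon of the ynone, while the acetal carbon bonds to the carbonyl-bearing carbon in a concerted, asynchronous thermal Diels–Alder reaction. This is the established behaviour of 1,1-dialkoxy-3-silyloxybutadienes toward acetylenic ketones and esters, which give 2-alkoxy-4-hydroxyaryl carbonyl compounds. The six-membered carbocycle is closed by intermolecular [4+2] annulation through the new Ar1–Ar2 and Ar5–Ar6 bonds; cyclohexa-1,4-diene 15 then aromatises by 1,4-elimination of methanol from the acetal carbon and the ring CH2, and dilute acid removes the silyl group of 16. No stereocentre is created, and the existing quaternary centre bears no hydrogen and lies two atoms from the reacting π-system, so it cannot be disturbed. The step needs regioselectivity, secured by the matched polarisation of diene and ynone, and chemoselectivity, secured because the ynone is the only electron-poor π-bond while the vinyl group and the trisubstituted alkenes are unactivated.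

Step 10
Reactants: 17 (3R,6E)-3-ethenyl-1-(4-hydroxy-2-methoxyphenyl)-3,7,11-trimethyldodeca-6,10-dien-1-one
Product: 18 (3R,6E)-1-(2,4-dihydroxyphenyl)-3-ethenyl-3,7,11-trimethyldodeca-6,10-dien-1-one
Conditions: MgI2·OEt2 (3 equiv), PhMe, 80 °C; then H2O, aq. Na2S2O3
Reagents that add atoms: none
Why: Chelation-directed ether cleavage, in which MgI2 binds the ketone oxygen and the ortho methoxy oxygen in a six-membered chelate so that iodide dealkylates only that methyl group by SN2, under conditions mild enough for the alkenes.

Compound list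
1 | (2E,6E)-farnesol | OC/C=C(\C)CC/C=C(\C)CCC=C(C)C | starting material
2 | methyl (2E,6E)-3,7,11-trimethyldodeca-2,6,10-trien-1-yl carbonate | COC(=O)OC/C=C(\C)CC/C=C(\C)CCC=C(C)C | intermediate
3 | dimethyl malonate | COC(=O)CC(=O)OC | starting material
4 | iodozinc enolate of dimethyl malonate | COC(=O)C=C(OC)O[Zn]I | intermediate (not isolated)
5 | dimethyl 2-[(3S,6E)-3,7,11-trimethyldodeca-1,6,10-trien-3-yl]propanedioate | C=C[C@](C)(CC/C=C(\C)CCC=C(C)C)C(C(=O)OC)C(=O)OC | intermediate
6 | methyl (3R,6E)-3-ethenyl-3,7,11-trimethyldodeca-6,10-dienoate | C=C[C@](C)(CC/C=C(\C)CCC=C(C)C)CC(=O)OC | intermediate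
7 | (3R,6E)-3-ethenyl-N-methoxy-N,3,7,11-tetramethyldodeca-6,10-dienamide | C=C[C@](C)(CC/C=C(\C)CCC=C(C)C)CC(=O)N(C)OC | intermediate
8 | (5R,8E)-5-ethenyl-5,9,13-trimethyltetradeca-8,12-dien-1-yn-3-one | C=C[C@](C)(CC/C=C(\C)CCC=C(C)C)CC(=O)C#C | intermediate
9 | acetyl chloride | CC(=O)Cl | starting material
10 | 1,1-dichloroethene | C=C(Cl)Cl | starting material
11 | 4,4,4-trichlorobutan-2-one | CC(=O)CC(Cl)(Cl)Cl | intermediate (not isolated)
12 | 4,4-dichlorobut-3-en-2-one | CC(=O)C=C(Cl)Cl | intermediate
13 | 4,4-dimethoxybut-3-en-2-one | CC(=O)C=C(OC)OC | intermediate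
14 | 1,1-dimethoxy-3-(trimethylsilyloxy)buta-1,3-diene | COC(OC)=CC(=C)O[Si](C)(C)C | intermediate
15 | (3R,6E)-1-[6,6-dimethoxy-4-(trimethylsilyloxy)cyclohexa-1,4-dien-1-yl]-3-ethenyl-3,7,11-trimethyldodeca-6,10-dien-1-one | C=C[C@](C)(CC/C=C(\C)CCC=C(C)C)CC(=O)C1=CCC(O[Si](C)(C)C)=CC1(OC)OC | intermediate (not isolated)
16 | (3R,6E)-3-ethenyl-1-[2-methoxy-4-(trimethylsilyloxy)phenyl]-3,7,11-trimethyldodeca-6,10-dien-1-one | C=C[C@](C)(CC/C=C(\C)CCC=C(C)C)CC(=O)c1ccc(O[Si](C)(C)C)cc1OC | intermediate (not isolated)
17 | (3R,6E)-3-ethenyl-1-(4-hydroxy-2-methoxyphenyl)-3,7,11-trimethyldodeca-6,10-dien-1-one | C=C[C@](C)(CC/C=C(\C)CCC=C(C)C)CC(=O)c1ccc(O)cc1OC | intermediate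
18 | (3R,6E)-1-(2,4-dihydroxyphenyl)-3-ethenyl-3,7,11-trimethyldodeca-6,10-dien-1-one | C=C[C@](C)(CC/C=C(\C)CCC=C(C)C)CC(=O)c1ccc(O)cc1O | target

Total step count: 10 (steps 1–5 to the ynone, steps 6–8 to the diene, steps 9 and 10).
Longest linear sequence: 7 steps (1, 2, 3, 4, 5, 9, 10).

Steps most likely to fail

Step 9. The ketene acetal terminus may add to the ynone in conjugate fashion without ring closure, the terminal ynone may oligomerise on warming, or the diene may hydrolyse before it reacts. The fallback abandons ring construction and attaches a preformed arene; it sets out from Weinreb amide 7 and returns to the route at 17. Commercial 4-bromo-3-methoxyphenol F1 is silylated (t-BuMe2SiCl, imidazole, DMF) to (4-bromo-3-methoxyphenoxy)(tert-butyl)dimethylsilane F2. Bromine–lithium exchange (n-BuLi, THF, −78 °C) gives [4-(tert-butyldimethylsilyloxy)-2-methoxyphenyl]lithium F3, which is acylated by 7 to (3R,6E)-1-[4-(tert-butyldimethylsilyloxy)-2-methoxyphenyl]-3-ethenyl-3,7,11-trimethyldodeca-6,10-dien-1-one F4. Bu4NF in THF at 0 °C should then release 17.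

Step 2. Ionisation of the hindered trisubstituted carbonate may be slow, attack at the unsubstituted allyl terminus may give linear product, and the catalyst may discriminate poorly between methyl and methylene at C3. The fallback replaces catalytic substitution by a sigmatropic rearrangement and a resolution; it sets out from farnesol 1 and returns at ester 6. Johnson–Claisen rearrangement of 1 with trimethyl orthoacetate (cat. propionic acid, 140 °C, methanol distilled off) passes through 1-methoxy-1-[(2E,6E)-farnesyloxy]ethene F5 and should give racemic methyl (6E)-3-ethenyl-3,7,11-trimethyldodeca-6,10-dienoate F6. Preparative chromatography on a polysaccharide chiral stationary phase separates 6 from its mirror image, methyl (3S,6E)-3-ethenyl-3,7,11-trimethyldodeca-6,10-dienoate F7, which is set aside.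

Step 10. Traces of HI may add to the trisubstituted alkenes or trigger cyclisation of the polyene chain, and dealkylation may stall because the free para phenol also binds magnesium. The fallback avoids the methyl ether altogether; it sets out from ynone 8 and returns at target 18.
- Dimedone F8 is silylated (Me3SiCl, Et3N) to 5,5-dimethyl-3-(trimethylsilyloxy)cyclohex-2-en-1-one F9 and then (LDA, Me3SiCl, THF, −78 °C) to 5,5-dimethyl-1,3-bis(trimethylsilyloxy)cyclohexa-1,3-diene F10.
- Heating 8 with F10 at about 140 °C should give the bicyclo[2.2.2]octadiene adduct F11, which loses 2-methylpropene by retro-Diels–Alder reaction (Alder–Rickert sequence).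
- This leaves (3R,6E)-1-[2,4-bis(trimethylsilyloxy)phenyl]-3-ethenyl-3,7,11-trimethyldodeca-6,10-dien-1-one F12, and dilute acid in THF gives 18.

Further compounds
F1 | step 9 | 4-bromo-3-methoxyphenol | COc1cc(O)ccc1Br
F2 | step 9 | (4-bromo-3-methoxyphenoxy)(tert-butyl)dimethylsilane | COc1cc(O[Si](C)(C)C(C)(C)C)ccc1Br
F3 | step 9 | [4-(tert-butyldimethylsilyloxy)-2-methoxyphenyl]lithium | [Li]c1ccc(O[Si](C)(C)C(C)(C)C)cc1OC
F4 | step 9 | (3R,6E)-1-[4-(tert-butyldimethylsilyloxy)-2-methoxyphenyl]-3-ethenyl-3,7,11-trimethyldodeca-6,10-dien-1-one | C=C[C@](C)(CC/C=C(\C)CCC=C(C)C)CC(=O)c1ccc(O[Si](C)(C)C(C)(C)C)cc1OC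
F5 | step 2 | 1-methoxy-1-[(2E,6E)-farnesyloxy]ethene | C=C(OC)OC/C=C(\C)CC/C=C(\C)CCC=C(C)C
F6 | step 2 | racemic methyl (6E)-3-ethenyl-3,7,11-trimethyldodeca-6,10-dienoate | C=CC(C)(CC/C=C(\C)CCC=C(C)C)CC(=O)OC
F7 | step 2 | methyl (3S,6E)-3-ethenyl-3,7,11-trimethyldodeca-6,10-dienoate | C=C[C@@](C)(CC/C=C(\C)CCC=C(C)C)CC(=O)OC
F8 | step 10 | dimedone (5,5-dimethylcyclohexane-1,3-dione) | CC1(C)CC(=O)CC(=O)C1
F9 | step 10 | 5,5-dimethyl-3-(trimethylsilyloxy)cyclohex-2-en-1-one | CC1(C)CC(=O)C=C(O[Si](C)(C)C)C1
F10 | step 10 | 5,5-dimethyl-1,3-bis(trimethylsilyloxy)cyclohexa-1,3-diene | C[Si](C)(C)OC1=CC(O[Si](C)(C)C)=CC(C)(C)C1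
F11 | step 10 | bicyclo[2.2.2]octadiene adduct of 8 and F10 (mixture of bridgehead diastereomers) | C=C[C@](C)(CC/C=C(\C)CCC=C(C)C)CC(=O)C1=CC2C(O[Si](C)(C)C)=CC1(O[Si](C)(C)C)CC2(C)C
F12 | step 10 | (3R,6E)-1-[2,4-bis(trimethylsilyloxy)phenyl]-3-ethenyl-3,7,11-trimethyldodeca-6,10-dien-1-one | C=C[C@](C)(CC/C=C(\C)CCC=C(C)C)CC(=O)c1ccc(O[Si](C)(C)C)cc1O[Si](C)(C)C
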